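The isoflavan is cut at C4–C4a. C4 carries ring D, whose three oxygens (ortho, ortho, para) make a C4 cation easy to reach. C4a of ring A sits para to the C7 oxygen and is already tied to C4 through O1–C2–C3. Ionising an acyclic syn-1-(ring D)-2-(ring B)-3-(3-benzyloxyphenoxy)propan-1-ol therefore closes pyran ring C, forms C4–C4a and sets C4 trans to C3 in one operation. C3, from an Evans aldol, is the only stereochemical input. An allyl ether marks the para oxygen of ring D, which later becomes O1 of ring F. The flavanone centre is set last by rhodium-catalysed asymmetric arylation of a chromone.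

Key step: step 11

Notes before the route
- Ring letters: A and C are the chroman of the isoflavan and B is its 3-aryl ring. D is the phloroglucinol ring, which is also the benzo ring of the flavanone. F is the pyranone ring and E is the 4-hydroxyphenyl ring.
- Assumption: the SMILES is read as 3R,4S (3,4-trans) in the isoflavan and 2S in the flavanone. BrZnCH2CO2Et solution, 25 and the (S)-ligand of step 15 are taken as purchasable.
- Ring D is formylated on the free phenol 9 and allylated afterwards. In the allyl ether, two of the three open positions lie next to the allyloxy group, and an aldehyde there would lead to the 8-linked flavanone.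
- Ring F is not built from a cinnamate or by catalytic cyclisation of a chalcone. Cinnamates isomerise and dimerise under light, and the oxa-Michael closure of 2'-hydroxychalcones is reversible. Instead an acetyl group is introduced, ring F is closed to an achiral chromone, and C2 is set by an irreversible C–C bond formation.
- The closure in step 11 is an attack on a trigonal cation. It is therefore classed as exo-trig, not as a displacement at a tetrahedral carbon.

Step 1
Reactants: 1 2,6-dimethoxyphenol
Product: 2 2-(benzyloxy)-1,3-dimethoxybenzene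
Conditions: BnBr, K2CO3, DMF, 50 °C
Reagents that add atoms: benzyl bromide, BrCc1ccccc1
Why: Williamson etherification masks the future 3'-OH of ring B as a hydrogenolysable ether and removes the para-directing dominance of the free phenol before the bromination.

Step 2
Reactants: 2 2-(benzyloxy)-1,3-dimethoxybenzene
Product: 3 2-(benzyloxy)-4-bromo-1,3-dimethoxybenzene
Conditions: NBS, MeCN, 0 °C → rt
Reagents that add atoms: N-bromosuccinimide, O=C1CCC(=O)N1Br
Why: In this electrophilic aromatic bromination the central alkoxy group of a 1,2,3-trialkoxybenzene is twisted out of conjugation, so bromine should enter at C4 (para to one methoxy, ortho to the other), which is the 1,2,3,4-pattern of ring B.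

Step 3
Reactants: 3 2-(benzyloxy)-4-bromo-1,3-dimethoxybenzene
Product: 4 ethyl [3-(benzyloxy)-2,4-dimethoxyphenyl]acetate
Conditions: BrZnCH2CO2Et, Pd2(dba)3 (1 mol %), XPhos (4 mol %), THF, 60 °C
Reagents that add atoms: (2-ethoxy-2-oxoethyl)zinc bromide, CCOC(=O)C[Zn]Br
Why: Negishi-type coupling of a Reformatsky reagent with an aryl bromide installs the acetate arm under neutral conditions, and the bulky biaryl phosphine handles the electron-rich, ortho-substituted bromide.

Step 4
Reactants: 4 ethyl [3-(benzyloxy)-2,4-dimethoxyphenyl]acetate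
Product: 5 [3-(benzyloxy)-2,4-dimethoxyphenyl]acetic acid
Conditions: LiOH, THF–MeOH–H2O, rt; then 1 M HCl
Reagents that add atoms: lithium hydroxide, [Li+].[OH-]
Why: Plain saponification of an unhindered ethyl ester leaves all three aryl ethers untouched.

Step 5
Reactants: 5 [3-(benzyloxy)-2,4-dimethoxyphenyl]acetic acid; 6 (S)-4-benzyl-2-oxazolidinone
Product: 8 (S)-4-benzyl-3-{[3-(benzyloxy)-2,4-dimethoxyphenyl]acetyl}oxazolidin-2-one, via mixed pivalic anhydride 7 (not isolated)
Conditions: PivCl, Et3N, THF, −20 °C; then LiCl, 6, rt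
Reagents that add atoms: pivaloyl chloride, CC(C)(C)C(=O)Cl (its atoms stay only in 7)
Why: N-acylation of the auxiliary through a mixed anhydride under LiCl/Et3N conditions needs no strong base, and the shielded pivaloyl carbonyl directs attack to the arylacetyl carbonyl.

Step 6
Reactants: 9 3,5-bis(benzyloxy)phenol
Product: 11 2,6-bis(benzyloxy)-4-hydroxybenzaldehyde, via aryl iminium ion 10 (not isolated)
Conditions: POCl3, DMF, 0 °C → rt; then H2O, 0 °C
Reagents that add atoms: N,N-dimethylformamide, CN(C)C=O; water, O
Why: Vilsmeier–Haack formylation of 3,5-dialkoxyphenols should favour the position para to the free hydroxyl, and the minor chelated ortho-hydroxy aldehyde is much less polar and is removed by crystallisation or chromatography.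

Step 7
Reactants: 11 2,6-bis(benzyloxy)-4-hydroxybenzaldehyde
Product: 12 4-(allyloxy)-2,6-bis(benzyloxy)benzaldehyde
Conditions: allyl bromide, K2CO3, DMF, rt
Reagents that add atoms: allyl bromide, C=CCBr
Why: Williamson etherification of the acidic para-formyl phenol tags the one ring D oxygen that must later be freed selectively beside benzyl ethers.

Step 8
Reactants: 8 (S)-4-benzyl-3-{[3-(benzyloxy)-2,4-dimethoxyphenyl]acetyl}oxazolidin-2-one; 12 4-(allyloxy)-2,6-bis(benzyloxy)benzaldehyde
Product: 15 (S)-4-benzyl-3-{(2S,3S)-3-[4-(allyloxy)-2,6-bis(benzyloxy)phenyl]-2-[3-(benzyloxy)-2,4-dimethoxyphenyl]-3-hydroxypropanoyl}oxazolidin-2-one, via Z boron enolate 13 (not isolated), via boron aldolate 14 (not isolated)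
Conditions: Bu2BOTf, Et3N, CH2Cl2, 0 °C; 12, −78 → 0 °C; pH 7 buffer, MeOH, H2O2, 0 °C
Reagents that add atoms: dibutylboron triflate, CCCCB(CCCC)OS(=O)(=O)C(F)(F)F (boron and butyl groups stay only in 13 and 14)
Why: In the Evans syn aldol the Z boron enolate reacts through a Zimmerman–Traxler chair with the auxiliary dipole opposed, so the aldehyde meets the enolate face away from the benzyl group and the 2S,3S adduct should result, while the Lewis-basic electron-rich aldehyde binds boron well and buffered work-up with amine-washed silica protects the acid-labile carbinol.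

Step 9
Reactants: 15 the syn aldol adduct
Product: 16 (1S,2R)-1-[4-(allyloxy)-2,6-bis(benzyloxy)phenyl]-2-[3-(benzyloxy)-2,4-dimethoxyphenyl]propane-1,3-diol
Conditions: LiBH4, H2O (1 equiv), Et2O–THF, 0 °C
Reagents that add atoms: none
Why: Reductive cleavage of the imide by hydride attack at the exocyclic carbonyl gives the 1,3-diol and returns the auxiliary, with no spatial change at the aryl-bearing centre (its descriptor turns from S to R only through the change in priorities).

Step 10
Reactants: 16 the (1S,2R)-diol; 17 3-(benzyloxy)phenol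
Product: 18 (1S,2R)-1-[4-(allyloxy)-2,6-bis(benzyloxy)phenyl]-2-[3-(benzyloxy)-2,4-dimethoxyphenyl]-3-[3-(benzyloxy)phenoxy]propan-1-ol (syn)
Conditions: PPh3, DIAD, toluene, 0 °C → rt
Reagents that add atoms: none
Why: In this Mitsunobu etherification the primary hydroxyl forms the oxyphosphonium ion far faster than the doubly ortho-flanked secondary carbinol, so the phenoxide displaces at CH2 and no stereocentre is touched.

Step 11
Reactants: 18 the syn aryl ether carbinol
Product: 20 (3R,4S)-4-[4-(allyloxy)-2,6-bis(benzyloxy)phenyl]-7-(benzyloxy)-3-[3-(benzyloxy)-2,4-dimethoxyphenyl]chroman (3,4-trans), via C4 benzylic cation 19 (not isolated)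
Conditions: Bi(OTf)3 (2 mol %), CH2Cl2–(CF3)2CHOH 4:1, 0.01 M, −20 °C
Reagents that add atoms: none
Why: Acid-assisted loss of water from the C4 hydroxyl gives planar cation 19, whose charge is spread over the 2-, 4- and 6-oxygens of ring D, so the carbinol configuration from step 8 is erased and either epimer would enter the same ion. The tethered ring A then attacks through the carbon para to its benzyloxy group and rearomatises, which is an intramolecular Friedel–Crafts alkylation by a benzylic alcohol, the established entry to 4-arylchromans. Ring C closes in a 6-exo-trig sense with respect to the C4=C1(ring D) bond of the quinone-methide-like resonance form, with the arene π bond inside the new ring, through a half-chair. The new C4 centre is governed by C3 alone: allylic strain places H3 in the plane of the cation next to an ortho-benzyloxy group, which puts the CH2O tether and ring B on opposite faces, so ring A must bond anti to ring B and the 3,4-trans (3R,4S) isomer should form, which is also the more stable one. Site selectivity (C4a against the carbon lying between the two ring A oxygens) rests on the crowding of that flanked position. Retention at C3 rests on ring closure outrunning loss of H3, which the non-basic, poorly nucleophilic medium, the low temperature and the high dilution all favour.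

Step 12
Reactants: 20 the trans 4-arylisoflavan allyl ether
Product: 21 1-{6-(allyloxy)-2,4-bis(benzyloxy)-3-[(3R,4S)-7-(benzyloxy)-3-[3-(benzyloxy)-2,4-dimethoxyphenyl]chroman-4-yl]phenyl}ethan-1-one
Conditions: AcOH (3 equiv), (CF3CO)2O (2 equiv), CH2Cl2, 0 °C
Reagents that add atoms: acetic acid, CC(=O)O
Why: Friedel–Crafts acylation by acetyl trifluoroacetate needs no Lewis acid that would strip benzyl ethers, and it should pick ring D, the only ring activated by three oxygens, whose two open positions are equivalent and which is deactivated after one acylation.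

Step 13
Reactants: 21 the acetyl allyl ether
Product: 22 1-{2,4-bis(benzyloxy)-3-[(3R,4S)-7-(benzyloxy)-3-[3-(benzyloxy)-2,4-dimethoxyphenyl]chroman-4-yl]-6-hydroxyphenyl}ethan-1-one
Conditions: Pd(PPh3)4 (5 mol %), morpholine, THF, rt
Reagents that add atoms: none
Why: In this Tsuji–Trost-type deallylation zerovalent palladium ionises the allyl aryl ether and morpholine traps the allyl fragment, which frees only the oxygen destined to become O1 of ring F and leaves benzyl ethers and ketone alone.

Step 14
Reactants: 22 the ortho-hydroxyacetophenone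
Product: 24 5,7-bis(benzyloxy)-6-[(3R,4S)-7-(benzyloxy)-3-[3-(benzyloxy)-2,4-dimethoxyphenyl]chroman-4-yl]-4H-chromen-4-one, via enaminone 23 (not isolated)
Conditions: Me2NCH(OMe)2, toluene, 90 °C; evaporate; conc. HCl, CH2Cl2, rt
Reagents that add atoms: N,N-dimethylformamide dimethyl acetal, COC(OC)N(C)C
Why: In this standard chromone synthesis the methyl ketone condenses with the amide acetal and acid then drives addition–elimination by the phenol, and since the other two ring D oxygens are benzylated only the 6-linked chromone can form.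

Step 15
Reactants: 24 the chromone; 25 4-(benzyloxy)phenylboronic acid
Product: 26 (2S)-5,7-bis(benzyloxy)-2-[4-(benzyloxy)phenyl]-6-[(3R,4S)-7-(benzyloxy)-3-[3-(benzyloxy)-2,4-dimethoxyphenyl]chroman-4-yl]chroman-4-one
Conditions: [Rh(OH)(cod)]2 (2.5 mol %), (S)-2,2'-bis[bis(3,4,5-trifluorophenyl)phosphino]-6,6'-dimethoxybiphenyl (5.5 mol %), toluene–H2O, 30 °C
Reagents that add atoms: none
Why: In this Hayashi–Miyaura asymmetric 1,4-addition to a chromone, a known entry to flavanones, the aryl–rhodium species with the electron-poor (S)-biaryl bisphosphine should insert C2=C3 from the face that gives 2S (the sense in which (S)-biaryl bisphosphines give S adducts with six-membered cyclic enones of this topology), the remote isoflavan centres should have little influence, and the nearly neutral medium prevents retro-oxa-Michael opening.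

Step 16
Reactants: 26 the pentabenzyl ether
Product: 27 (2S)-5,7-dihydroxy-6-[(3R,4S)-7-hydroxy-3-(3-hydroxy-2,4-dimethoxyphenyl)chroman-4-yl]-2-(4-hydroxyphenyl)chroman-4-one (CNP0267463.1)
Conditions: H2 (1 atm), 10 % Pd/C, EtOAc–MeOH, rt
Reagents that add atoms: none
Why: Neutral hydrogenolysis removes all five benzyl ethers at once, while the methyl ethers, the electron-rich chelated flavanone carbonyl and the three stereocentres, none of which carries a leaving group or meets acid or base, should persist.

Compound list
1 | 2,6-dimethoxyphenol | COc1cccc(OC)c1O | starting material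
2 | 2-(benzyloxy)-1,3-dimethoxybenzene | COc1cccc(OC)c1OCc1ccccc1 | intermediate
3 | 2-(benzyloxy)-4-bromo-1,3-dimethoxybenzene | COc1ccc(Br)c(OC)c1OCc1ccccc1 | intermediate
4 | ethyl [3-(benzyloxy)-2,4-dimethoxyphenyl]acetate | CCOC(=O)Cc1ccc(OC)c(OCc2ccccc2)c1OC | intermediate
5 | [3-(benzyloxy)-2,4-dimethoxyphenyl]acetic acid | OC(=O)Cc1ccc(OC)c(OCc2ccccc2)c1OC | intermediate
6 | (S)-4-benzyl-2-oxazolidinone | O=C1OC[C@H](Cc2ccccc2)N1 | starting material
7 | [3-(benzyloxy)-2,4-dimethoxyphenyl]acetic pivalic anhydride | CC(C)(C)C(=O)OC(=O)Cc1ccc(OC)c(OCc2ccccc2)c1OC | intermediate (not isolated)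
8 | (S)-4-benzyl-3-{[3-(benzyloxy)-2,4-dimethoxyphenyl]acetyl}oxazolidin-2-one | COc1ccc(CC(=O)N2C(=O)OC[C@@H]2Cc2ccccc2)c(OC)c1OCc1ccccc1 | intermediate
9 | 3,5-bis(benzyloxy)phenol | Oc1cc(OCc2ccccc2)cc(OCc2ccccc2)c1 | starting material
10 | [2,6-bis(benzyloxy)-4-hydroxybenzylidene]dimethyliminium ion | C[N+](C)=Cc1c(OCc2ccccc2)cc(O)cc1OCc1ccccc1 | intermediate (not isolated)
11 | 2,6-bis(benzyloxy)-4-hydroxybenzaldehyde | O=Cc1c(OCc2ccccc2)cc(O)cc1OCc1ccccc1 | intermediate
12 | 4-(allyloxy)-2,6-bis(benzyloxy)benzaldehyde | C=CCOc1cc(OCc2ccccc2)c(C=O)c(OCc2ccccc2)c1 | intermediate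
13 | Z dibutylboron enolate of 8 | CCCCB(CCCC)O/C(=C\c1ccc(OC)c(OCc2ccccc2)c1OC)N1C(=O)OC[C@@H]1Cc1ccccc1 | intermediate (not isolated)
14 | O-dibutylboryl derivative of aldol 15 | COc1ccc([C@H](C(=O)N2C(=O)OC[C@@H]2Cc2ccccc2)[C@H](OB(CCCC)CCCC)c2c(OCc3ccccc3)cc(OCC=C)cc2OCc2ccccc2)c(OC)c1OCc1ccccc1 | intermediate (not isolated)
15 | (2S,3S) syn aldol adduct on the (S)-auxiliary | COc1ccc([C@H](C(=O)N2C(=O)OC[C@@H]2Cc2ccccc2)[C@H](O)c2c(OCc3ccccc3)cc(OCC=C)cc2OCc2ccccc2)c(OC)c1OCc1ccccc1 | intermediate
16 | (1S,2R)-1-(ring D aryl)-2-(ring B aryl)propane-1,3-diol | COc1ccc([C@H](CO)[C@H](O)c2c(OCc3ccccc3)cc(OCC=C)cc2OCc2ccccc2)c(OC)c1OCc1ccccc1 | intermediate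
17 | 3-(benzyloxy)phenol | Oc1cccc(OCc2ccccc2)c1 | starting material
18 | (1S,2R) syn-1-(ring D aryl)-2-(ring B aryl)-3-[3-(benzyloxy)phenoxy]propan-1-ol | COc1ccc([C@H](COc2cccc(OCc3ccccc3)c2)[C@H](O)c2c(OCc3ccccc3)cc(OCC=C)cc2OCc2ccccc2)c(OC)c1OCc1ccccc1 | intermediate
19 | C4 benzylic cation derived from 18 | COc1ccc([C@H](COc2cccc(OCc3ccccc3)c2)[CH+]c2c(OCc3ccccc3)cc(OCC=C)cc2OCc2ccccc2)c(OC)c1OCc1ccccc1 | intermediate (not isolated)
20 | (3R,4S) trans-4-(ring D aryl)isoflavan, allyl ether | COc1ccc([C@@H]2COc3cc(OCc4ccccc4)ccc3[C@H]2c2c(OCc3ccccc3)cc(OCC=C)cc2OCc2ccccc2)c(OC)c1OCc1ccccc1 | intermediate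
21 | ring D acetyl derivative of 20 | COc1ccc([C@@H]2COc3cc(OCc4ccccc4)ccc3[C@H]2c2c(OCc3ccccc3)cc(OCC=C)c(C(C)=O)c2OCc2ccccc2)c(OC)c1OCc1ccccc1 | intermediate
22 | ortho-hydroxyacetophenone (21 without allyl) | COc1ccc([C@@H]2COc3cc(OCc4ccccc4)ccc3[C@H]2c2c(OCc3ccccc3)cc(O)c(C(C)=O)c2OCc2ccccc2)c(OC)c1OCc1ccccc1 | intermediate
23 | (E)-3-(dimethylamino)prop-2-en-1-one derived from 22 | COc1ccc([C@@H]2COc3cc(OCc4ccccc4)ccc3[C@H]2c2c(OCc3ccccc3)cc(O)c(C(=O)/C=C/N(C)C)c2OCc2ccccc2)c(OC)c1OCc1ccccc1 | intermediate (not isolated)
24 | 5,7-bis(benzyloxy)-6-[(3R,4S)-isoflavan-4-yl]chromone | COc1ccc([C@@H]2COc3cc(OCc4ccccc4)ccc3[C@H]2c2c(OCc3ccccc3)cc3occc(=O)c3c2OCc2ccccc2)c(OC)c1OCc1ccccc1 | intermediate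
25 | 4-(benzyloxy)phenylboronic acid | OB(O)c1ccc(OCc2ccccc2)cc1 | starting material
26 | (2S)-flavanone, pentabenzyl ether | COc1ccc([C@@H]2COc3cc(OCc4ccccc4)ccc3[C@H]2c2c(OCc3ccccc3)cc3c(c2OCc2ccccc2)C(=O)C[C@@H](c2ccc(OCc4ccccc4)cc2)O3)c(OC)c1OCc1ccccc1 | intermediate
27 | CNP0267463.1 | COc1ccc([C@@H]2COc3cc(O)ccc3[C@H]2c2c(O)cc3c(c2O)C(=O)C[C@@H](c2ccc(O)cc2)O3)c(OC)c1O | target

Total step count: 16.
Longest linear sequence: 14 (steps 1–5 and 8–16).

Steps most likely to fail

Step 11. What may go wrong: proton loss from C3 of cation 19 followed by re-protonation of the stilbene-type alkene, which erodes the C3 configuration. Closure through the ring A carbon between the two oxygens, or capture of the cation by the 2'-methoxy oxygen, may also compete.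
Fallback (an uncharged electrophile in place of a free cation): the fallback sets out from 18. The allyl group is removed first (Pd(PPh3)4, K2CO3, MeOH, rt) to give the para-hydroxybenzylic alcohol F1. A weak acid (diphenyl phosphate, 5 mol %, CH2Cl2, −20 °C) dehydrates it to the para-quinone methide F2, in which H3 is far less acidic than in the cation. The same hydrogen-bonding catalyst promotes the known 1,6-conjugate, Friedel–Crafts type addition, here intramolecular from ring A, to give the trans 4-arylisoflavan phenol F3. O-allylation (allyl bromide, K2CO3, DMF) comes back to the route at 20.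

Step 12. What may go wrong: competing acylation on ring A or ring B, or ipso protonation of ring D by the liberated acid with cleavage of the C4–ring D bond.
Fallback (intramolecular O-to-C acyl transfer in place of an intermolecular substitution): the fallback sets out from 20. Deallylation (Pd(PPh3)4, morpholine, THF) gives the trans 4-arylisoflavan phenol F3, and acetylation on oxygen (Ac2O, pyridine) gives the aryl acetate F4. A photo-Fries rearrangement (254 nm, MeCN) then moves the acetyl group within the solvent cage to the only open kind of ortho position, the para position being blocked by C4. This comes back to the route at 22.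

Step 15. What may go wrong: slow insertion into the electron-rich 5,7-dialkoxychromone, so that protodeboronation of 25 outruns the addition, or poor facial selectivity.
Fallback (substrate diastereomers separated in place of catalyst control): the fallback sets out from 22. Claisen–Schmidt condensation with commercial 4-(benzyloxy)benzaldehyde (KOH, EtOH–THF, rt) gives the 2'-hydroxychalcone F5. NaOAc in refluxing EtOH closes ring F by oxa-Michael addition to 26 together with the 2R epimer F6. Because the isoflavan part is one enantiomer, these two are diastereomers and can be separated by chromatography or crystallisation. F6 is re-equilibrated through F5 under the same conditions. The fallback comes back to the route at 26.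

Further compounds
F1 | step 11 | (1S,2R)-1-[2,6-bis(benzyloxy)-4-hydroxyphenyl]-2-[3-(benzyloxy)-2,4-dimethoxyphenyl]-3-[3-(benzyloxy)phenoxy]propan-1-ol | COc1ccc([C@H](COc2cccc(OCc3ccccc3)c2)[C@H](O)c2c(OCc3ccccc3)cc(O)cc2OCc2ccccc2)c(OC)c1OCc1ccccc1
F2 | step 11 | 3,5-bis(benzyloxy)-4-{(2R)-2-[3-(benzyloxy)-2,4-dimethoxyphenyl]-3-[3-(benzyloxy)phenoxy]propylidene}cyclohexa-2,5-dien-1-one | COc1ccc([C@H](COc2cccc(OCc3ccccc3)c2)C=C2C(OCc3ccccc3)=CC(=O)C=C2OCc2ccccc2)c(OC)c1OCc1ccccc1
F3 | step 11 | 3,5-bis(benzyloxy)-4-[(3R,4S)-7-(benzyloxy)-3-[3-(benzyloxy)-2,4-dimethoxyphenyl]chroman-4-yl]phenol | COc1ccc([C@@H]2COc3cc(OCc4ccccc4)ccc3[C@H]2c2c(OCc3ccccc3)cc(O)cc2OCc2ccccc2)c(OC)c1OCc1ccccc1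
F4 | step 12 | 3,5-bis(benzyloxy)-4-[(3R,4S)-7-(benzyloxy)-3-[3-(benzyloxy)-2,4-dimethoxyphenyl]chroman-4-yl]phenyl acetate | COc1ccc([C@@H]2COc3cc(OCc4ccccc4)ccc3[C@H]2c2c(OCc3ccccc3)cc(OC(C)=O)cc2OCc2ccccc2)c(OC)c1OCc1ccccc1
F5 | step 15 | (E)-2'-hydroxychalcone from 22 and 4-(benzyloxy)benzaldehyde | COc1ccc([C@@H]2COc3cc(OCc4ccccc4)ccc3[C@H]2c2c(OCc3ccccc3)cc(O)c(C(=O)/C=C/c3ccc(OCc4ccccc4)cc3)c2OCc2ccccc2)c(OC)c1OCc1ccccc1
F6 | step 15 | 2R epimer of 26 | COc1ccc([C@@H]2COc3cc(OCc4ccccc4)ccc3[C@H]2c2c(OCc3ccccc3)cc3c(c2OCc2ccccc2)C(=O)C[C@H](c2ccc(OCc4ccccc4)cc2)O3)c(OC)c1OCc1ccccc1
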